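**Plan**

- Retrosynthesis: the C5'–O bond is cut first (hydroquinone ⇐ p-quinone ⇐ monophenol). Then come the exocyclic N–C bond to the dehydrohydantoin, the C2–N bond, and the imidazole C4–C and C5–C bonds to the two benzylic carbons.
- Enabling feature: the 2'-OH and 5'-OH groups are para to each other on the pentasubstituted benzene ring. In the 2-hydroxy-3,4-dimethoxybenzyl precursor, C5' is therefore the free para position of the 2'-phenol, whose ortho carbons C1' and C3' are substituted.
- Forward: no ring is built. The imidazole (4,5-diiodo-1-methylimidazole) and the dehydrohydantoin (1-methylparabanic acid) are bought. The C5 benzyl group and then the C4 benzyl group are attached by iodine–magnesium exchange, aldehyde addition and ionic deoxygenation. C2 azidation, hydrogenation and condensation follow, then phenol-to-quinone oxidation and quinone reduction.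
- Stereochemistry: the target has none; the carbinol centres formed on the way are racemic and are erased by deoxygenation.

Key step: step 9

Remark: naamidine E has no stereogenic element, so the constitution drawn is the single species to be made. The carbinol carbons of 5 and 9 and C5' of 21 are formed racemic and disappear within the route.

**Route**

Step 1
Reactants: 1 2-hydroxy-3,4-dimethoxybenzaldehyde
Product: 2 2-(benzyloxy)-3,4-dimethoxybenzaldehyde
Conditions: BnBr, K2CO3, DMF, rt
Reagents that add atoms: benzyl bromide, BrCc1ccccc1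
Why: Williamson ether synthesis on the carbonate-generated phenoxide gives a benzyl ether that should survive Grignard and organolithium reagents and brief dilute acid, and that is removed later in the same hydrogenation that reduces the azide.

Step 2
Reactants: 3 4,5-diiodo-1-methyl-1H-imidazole; 2 2-(benzyloxy)-3,4-dimethoxybenzaldehyde
Product: 5 rac-[2-(benzyloxy)-3,4-dimethoxyphenyl](4-iodo-1-methyl-1H-imidazol-5-yl)methanol, via (4-iodo-1-methyl-1H-imidazol-5-yl)magnesium bromide 4 (not isolated)
Conditions: EtMgBr (1.05 equiv), THF, 0 °C; then 2, 0 °C → rt; aq NH4Cl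
Reagents that add atoms: none
Why: Iodine–magnesium exchange of 1-alkyl-4,5-diiodoimidazoles takes place at C5, where the carbanion is stabilised by the adjacent N1, and the Grignard reagent adds to the aldehyde (Grignard addition) to give a racemic carbinol whose stereocentre is removed in step 3.

Step 3
Reactants: 5 rac-[2-(benzyloxy)-3,4-dimethoxyphenyl](4-iodo-1-methyl-1H-imidazol-5-yl)methanol
Product: 6 5-[2-(benzyloxy)-3,4-dimethoxybenzyl]-4-iodo-1-methyl-1H-imidazole
Conditions: Et3SiH (5 equiv), TFA (10 equiv), CH2Cl2, 0 °C → rt; aq NaHCO3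
Reagents that add atoms: none
Why: Ionic hydrogenation: the diarylcarbinol ionises to a cation stabilised by the para-methoxy and ortho-benzyloxy groups and is captured by hydride from the silane, while the C4–I bond and, in dilute acid at short reaction time, the aryl benzyl ether should stay intact.

Step 4
Reactants: 6 5-[2-(benzyloxy)-3,4-dimethoxybenzyl]-4-iodo-1-methyl-1H-imidazole; 7 4-methoxybenzaldehyde
Product: 9 rac-{5-[2-(benzyloxy)-3,4-dimethoxybenzyl]-1-methyl-1H-imidazol-4-yl}(4-methoxyphenyl)methanol, via {5-[2-(benzyloxy)-3,4-dimethoxybenzyl]-1-methyl-1H-imidazol-4-yl}magnesium bromide 8 (not isolated)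
Conditions: EtMgBr (1.3 equiv), THF, rt; then 7, rt; aq NH4Cl
Reagents that add atoms: none
Why: 4-Iodoimidazoles undergo iodine–magnesium exchange with EtMgBr at room temperature and 6 offers no hydrogen acidic enough to quench the reagent, so the C4 Grignard reagent should add to 4-methoxybenzaldehyde (Grignard addition) to give a racemic carbinol whose stereocentre is erased in step 5.

Step 5
Reactants: 9 rac-{5-[2-(benzyloxy)-3,4-dimethoxybenzyl]-1-methyl-1H-imidazol-4-yl}(4-methoxyphenyl)methanol
Product: 10 5-[2-(benzyloxy)-3,4-dimethoxybenzyl]-4-(4-methoxybenzyl)-1-methyl-1H-imidazole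
Conditions: Et3SiH (10 equiv), TFA (10 equiv), CH2Cl2, 0 °C → rt; aq NaHCO3
Reagents that add atoms: none
Why: Ionic hydrogenation as in step 3: the p-anisyl-stabilised cation at the C4 carbinol carbon is reduced by a large excess of silane, which should keep intermolecular hydride transfer ahead of attack by the neighbouring aryl ring.

Step 6
Reactants: 10 5-[2-(benzyloxy)-3,4-dimethoxybenzyl]-4-(4-methoxybenzyl)-1-methyl-1H-imidazole
Product: 13 2-azido-5-[2-(benzyloxy)-3,4-dimethoxybenzyl]-4-(4-methoxybenzyl)-1-methyl-1H-imidazole, via the 2-lithioimidazole 11 (not isolated), via the lithium 1-(imidazol-2-yl)-3-tosyltriazenide 12 (not isolated)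
Conditions: n-BuLi (1.1 equiv), THF, –78 °C; TsN3, –78 °C → rt; aq NH4Cl
Reagents that add atoms: 4-methylbenzenesulfonyl azide (tosyl azide), Cc1ccc(S(=O)(=O)N=[N+]=[N-])cc1
Why: C2–H of a 1-methylimidazole, flanked by both nitrogens, is the kinetically most acidic C–H and is lithiated at –78 °C, and the 2-lithioimidazole adds to the terminal nitrogen of tosyl azide to give a triazenide that loses sulfinate on warming (electrophilic azide transfer to an organolithium).

Step 7
Reactants: 13 2-azido-5-[2-(benzyloxy)-3,4-dimethoxybenzyl]-4-(4-methoxybenzyl)-1-methyl-1H-imidazole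
Product: 15 6-{[2-amino-4-(4-methoxybenzyl)-1-methyl-1H-imidazol-5-yl]methyl}-2,3-dimethoxyphenol, via 2-amino-5-[2-(benzyloxy)-3,4-dimethoxybenzyl]-4-(4-methoxybenzyl)-1-methyl-1H-imidazole 14 (not isolated)
Conditions: H2 (1 atm), 10% Pd/C, MeOH, rt; filtration under Ar
Reagents that add atoms: none
Why: Catalytic hydrogenation over palladium reduces the azide to the amine with loss of dinitrogen and then hydrogenolyses the aryl benzyl ether, while the methyl ethers and the diarylmethane C–C bonds are inert.

Step 8
Reactants: 15 6-{[2-amino-4-(4-methoxybenzyl)-1-methyl-1H-imidazol-5-yl]methyl}-2,3-dimethoxyphenol; 16 1-methylparabanic acid (1-methylimidazolidine-2,4,5-trione)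
Product: 20 5'-deoxynaamidine E, 4-{[5-(2-hydroxy-3,4-dimethoxybenzyl)-4-(4-methoxybenzyl)-1-methyl-1H-imidazol-2-yl]amino}-1-methyl-1H-imidazole-2,5-dione, via 1-methyl-4-(trimethylsilyloxy)-1H-imidazole-2,5-dione 17 (not isolated), via the O-trimethylsilyl ether of 15 18 (not isolated), via the O-trimethylsilyl ether of 20 19 (not isolated)
Conditions: 16 (1.5 equiv), BSA, MeCN, 80 °C; 15, BSA, MeCN, rt; combine, PhMe, 100 °C; aq NH4Cl
Reagents that add atoms: none
Why: Silyl-mediated condensation (addition–elimination at an O-silyl imidate): the exocyclic amino group of the 2-aminoimidazole attacks C4 of the silylated parabanic acid, the carbon activated as the silyl imidate and by the adjacent C5 carbonyl, and loss of silanol gives the acylamidine with the N-methyl group remote from the new C–N bond, the silylated phenol being inert and freed on aqueous work-up.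

Step 9
Reactants: 20 5'-deoxynaamidine E
Product: 22 naamidine E quinone, 2,3-dimethoxy-5-{[4-(4-methoxybenzyl)-1-methyl-2-[(1-methyl-2,5-dioxo-2,5-dihydro-1H-imidazol-4-yl)amino]-1H-imidazol-5-yl]methyl}-1,4-benzoquinone, via the C5' nitrosodisulfonate adduct (4-[bis(sulfonato)aminooxy]cyclohexa-2,5-dienone, dipotassium salt, racemic at C5') 21 (not isolated)
Conditions: (KSO3)2NO (2.5 equiv), aq KH2PO4, acetone, 0 °C → rt
Reagents that add atoms: potassium nitrosodisulfonate (Fremy's salt), [O]N(S(=O)(=O)[O-])S(=O)(=O)[O-].[K+].[K+]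
Why: Teuber oxidation: the nitrosodisulfonate radical abstracts the hydrogen atom of the 2'-OH, the only O–H bond in 20, and a second nitrosodisulfonate couples through its oxygen with the aryloxyl radical at the para carbon C5' to give dienone 21, which loses imidodisulfonate together with the C5' hydrogen to give the p-quinone, so that the new C5'–O bond carries an oxygen atom of the reagent. The closest known reaction is the oxidation of ortho-alkoxy, ortho'-alkyl phenols with a free para position to p-benzoquinones by Fremy's salt, as used for ubiquinone-type 2,3-dimethoxy-1,4-benzoquinones. No ring closes, and no stereocentre remains, because the sp3 carbon C5' of 21 returns to sp2 in the elimination. The step needs site selectivity on the phenol ring and chemoselectivity over the rest of the molecule: the ortho carbons C1' and C3' are substituted and the meta carbon C6' carries no spin density, so that C5' is the only open position for radical coupling. Hydrogen-atom abstraction selects the phenol over the anisole ring and the benzylic methylene groups, and the acylamidine on C2 lowers the electron density of the imidazole, so that electron transfer from the heterocycle should not compete. The phosphate buffer keeps the medium near neutral and should spare the base-sensitive dehydrohydantoin.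

Step 10
Reactants: 22 naamidine E quinone
Product: 23 naamidine E
Conditions: Na2S2O4 (3 equiv), degassed EtOAc/H2O, rt, Ar
Reagents that add atoms: none
Why: Dithionite reduction of a 1,4-benzoquinone to the hydroquinone (electron transfer, then protonation) should be far faster than any reaction at the acylamidine C=N bond, and the tetraoxygenated hydroquinone is isolated under argon because it re-oxidises in air.

**Compound list**

1 | 2-hydroxy-3,4-dimethoxybenzaldehyde | COc1ccc(C=O)c(O)c1OC | starting material
2 | 2-(benzyloxy)-3,4-dimethoxybenzaldehyde | COc1ccc(C=O)c(OCc2ccccc2)c1OC | intermediate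
3 | 4,5-diiodo-1-methyl-1H-imidazole | Cn1cnc(I)c1I | starting material
4 | (4-iodo-1-methyl-1H-imidazol-5-yl)magnesium bromide (not isolated) | Cn1cnc(I)c1[Mg]Br | intermediate
5 | rac-[2-(benzyloxy)-3,4-dimethoxyphenyl](4-iodo-1-methyl-1H-imidazol-5-yl)methanol | COc1ccc(C(O)c2c(I)ncn2C)c(OCc2ccccc2)c1OC | intermediate
6 | 5-[2-(benzyloxy)-3,4-dimethoxybenzyl]-4-iodo-1-methyl-1H-imidazole | COc1ccc(Cc2c(I)ncn2C)c(OCc2ccccc2)c1OC | intermediate
7 | 4-methoxybenzaldehyde | COc1ccc(C=O)cc1 | starting material
8 | {5-[2-(benzyloxy)-3,4-dimethoxybenzyl]-1-methyl-1H-imidazol-4-yl}magnesium bromide (not isolated) | COc1ccc(Cc2c([Mg]Br)ncn2C)c(OCc2ccccc2)c1OC | intermediate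
9 | rac-{5-[2-(benzyloxy)-3,4-dimethoxybenzyl]-1-methyl-1H-imidazol-4-yl}(4-methoxyphenyl)methanol | COc1ccc(C(O)c2ncn(C)c2Cc2ccc(OC)c(OC)c2OCc2ccccc2)cc1 | intermediate
10 | 5-[2-(benzyloxy)-3,4-dimethoxybenzyl]-4-(4-methoxybenzyl)-1-methyl-1H-imidazole | COc1ccc(Cc2ncn(C)c2Cc2ccc(OC)c(OC)c2OCc2ccccc2)cc1 | intermediate
11 | {5-[2-(benzyloxy)-3,4-dimethoxybenzyl]-4-(4-methoxybenzyl)-1-methyl-1H-imidazol-2-yl}lithium (not isolated) | COc1ccc(Cc2nc([Li])n(C)c2Cc2ccc(OC)c(OC)c2OCc2ccccc2)cc1 | intermediate
12 | lithium 1-{5-[2-(benzyloxy)-3,4-dimethoxybenzyl]-4-(4-methoxybenzyl)-1-methyl-1H-imidazol-2-yl}-3-tosyltriazenide (not isolated) | COc1ccc(Cc2nc(N=N[N-]S(=O)(=O)c3ccc(C)cc3)n(C)c2Cc2ccc(OC)c(OC)c2OCc2ccccc2)cc1.[Li+] | intermediate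
13 | 2-azido-5-[2-(benzyloxy)-3,4-dimethoxybenzyl]-4-(4-methoxybenzyl)-1-methyl-1H-imidazole | COc1ccc(Cc2nc(N=[N+]=[N-])n(C)c2Cc2ccc(OC)c(OC)c2OCc2ccccc2)cc1 | intermediate
14 | 2-amino-5-[2-(benzyloxy)-3,4-dimethoxybenzyl]-4-(4-methoxybenzyl)-1-methyl-1H-imidazole (not isolated in step 7) | COc1ccc(Cc2nc(N)n(C)c2Cc2ccc(OC)c(OC)c2OCc2ccccc2)cc1 | intermediate
15 | 6-{[2-amino-4-(4-methoxybenzyl)-1-methyl-1H-imidazol-5-yl]methyl}-2,3-dimethoxyphenol | COc1ccc(Cc2nc(N)n(C)c2Cc2ccc(OC)c(OC)c2O)cc1 | intermediate
16 | 1-methylparabanic acid (1-methylimidazolidine-2,4,5-trione) | CN1C(=O)NC(=O)C1=O | starting material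
17 | 1-methyl-4-(trimethylsilyloxy)-1H-imidazole-2,5-dione (not isolated) | CN1C(=O)N=C(O[Si](C)(C)C)C1=O | intermediate
18 | O-trimethylsilyl ether of 15 (not isolated) | COc1ccc(Cc2nc(N)n(C)c2Cc2ccc(OC)c(OC)c2O[Si](C)(C)C)cc1 | intermediate
19 | O-trimethylsilyl ether of 20 (not isolated) | COc1ccc(Cc2nc(NC3=NC(=O)N(C)C3=O)n(C)c2Cc2ccc(OC)c(OC)c2O[Si](C)(C)C)cc1 | intermediate
20 | 5'-deoxynaamidine E (2-hydroxy-3,4-dimethoxybenzyl phenol) | COc1ccc(Cc2nc(NC3=NC(=O)N(C)C3=O)n(C)c2Cc2ccc(OC)c(OC)c2O)cc1 | intermediate
21 | C5' nitrosodisulfonate adduct of 20, dipotassium salt, racemic at C5' (not isolated) | COc1ccc(Cc2nc(NC3=NC(=O)N(C)C3=O)n(C)c2CC2=CC(ON(S(=O)(=O)[O-])S(=O)(=O)[O-])C(OC)=C(OC)C2=O)cc1.[K+].[K+] | intermediate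
22 | naamidine E quinone | COc1ccc(Cc2nc(NC3=NC(=O)N(C)C3=O)n(C)c2CC2=CC(=O)C(OC)=C(OC)C2=O)cc1 | intermediate
23 | naamidine E | COc1ccc(Cc2nc(NC3=NC(=O)N(C)C3=O)n(C)c2Cc2cc(O)c(OC)c(OC)c2O)cc1 | target

**Count and risks**

Total step count: 10. Longest linear sequence: 10 steps (1 → 23 through steps 1–10); the imidazole 3 enters at step 2, aldehyde 7 at step 4 and 16 at step 8.

Steps most likely to fail:

1. Step 9. Oxidative degradation at the 2-(acylamidino)imidazole, or hydrolytic opening of the dehydrohydantoin in the aqueous buffer, may compete with hydrogen-atom abstraction at the phenol, and low solubility may slow the oxidation. The fallback moves the same phenol-to-p-quinone oxidation to the azide stage, where neither an amino nor an acylamidine group is present. It sets out from azide 13. Acidolytic debenzylation (TFA, pentamethylbenzene, rt) should give 6-{[2-azido-4-(4-methoxybenzyl)-1-methyl-1H-imidazol-5-yl]methyl}-2,3-dimethoxyphenol F1. Fremy's salt (aq KH2PO4, acetone) should then give, through the C5' nitrosodisulfonate adduct F2, the azido quinone F3. Hydrogenation (H2, Pd/C, MeOH) should reduce the quinone to the azido hydroquinone F4 and then the azide, giving the amino hydroquinone F5. F5 is kept under argon and silylated with BSA to its bis(trimethylsilyl) ether F6. F6 is condensed with silyl imidate 17 (PhMe, 100 °C) to give the bis(trimethylsilyl) ether of naamidine E F7. Aqueous work-up comes back to the route at the target 23.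

2. Step 5. The benzylic cation at the C4 carbinol carbon may be captured by C6' of the neighbouring trioxygenated ring (six-membered Friedel–Crafts cyclisation) before hydride transfer, and the benzyl ether may be lost by acidolysis. The fallback avoids the cation: it sets out from iodide 6 and uses a Negishi cross-coupling with commercial 4-methoxybenzylzinc chloride (Pd(OAc)2, SPhos, THF, rt → 50 °C). This forms the C4–CH2 bond directly and comes back to the route at 10, so steps 4 and 5 are replaced by one step.

3. Step 7. The strongly coordinating 2-aminoimidazole formed first may poison the catalyst, so that O-debenzylation stalls, and a long reaction exposes the electron-rich aminophenol to adventitious air. The fallback separates the two reductions without hydrogen gas. It sets out from azide 13: zinc dust and NH4Cl in EtOH/H2O should reduce only the azide to give 14, which is isolated. Acidolytic debenzylation of 14 (TFA, pentamethylbenzene, rt; basic work-up under argon) then comes back to the route at 15.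

**Further compounds**

F1 | step 9 | 6-{[2-azido-4-(4-methoxybenzyl)-1-methyl-1H-imidazol-5-yl]methyl}-2,3-dimethoxyphenol | COc1ccc(Cc2nc(N=[N+]=[N-])n(C)c2Cc2ccc(OC)c(OC)c2O)cc1
F2 | step 9 | C5' nitrosodisulfonate adduct of F1, dipotassium salt, racemic at C5' | COc1ccc(Cc2nc(N=[N+]=[N-])n(C)c2CC2=CC(ON(S(=O)(=O)[O-])S(=O)(=O)[O-])C(OC)=C(OC)C2=O)cc1.[K+].[K+]
F3 | step 9 | 5-{[2-azido-4-(4-methoxybenzyl)-1-methyl-1H-imidazol-5-yl]methyl}-2,3-dimethoxy-1,4-benzoquinone | COc1ccc(Cc2nc(N=[N+]=[N-])n(C)c2CC2=CC(=O)C(OC)=C(OC)C2=O)cc1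
F4 | step 9 | 5-{[2-azido-4-(4-methoxybenzyl)-1-methyl-1H-imidazol-5-yl]methyl}-2,3-dimethoxybenzene-1,4-diol | COc1ccc(Cc2nc(N=[N+]=[N-])n(C)c2Cc2cc(O)c(OC)c(OC)c2O)cc1
F5 | step 9 | 5-{[2-amino-4-(4-methoxybenzyl)-1-methyl-1H-imidazol-5-yl]methyl}-2,3-dimethoxybenzene-1,4-diol | COc1ccc(Cc2nc(N)n(C)c2Cc2cc(O)c(OC)c(OC)c2O)cc1
F6 | step 9 | bis(trimethylsilyl) ether of F5 | COc1ccc(Cc2nc(N)n(C)c2Cc2cc(O[Si](C)(C)C)c(OC)c(OC)c2O[Si](C)(C)C)cc1
F7 | step 9 | bis(trimethylsilyl) ether of naamidine E | COc1ccc(Cc2nc(NC3=NC(=O)N(C)C3=O)n(C)c2Cc2cc(O[Si](C)(C)C)c(OC)c(OC)c2O[Si](C)(C)C)cc1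
F0 | step 5 | none | none
F0 | step 7 | none | none
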